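**Retrosynthetic overview**

1. Locants of the target (labdane numbering) are used for all intermediates: ring A = C1–C5, C10; ring B = C5–C10; C17 = CH2 on C8; C20 = CH3 on C10; side chain C11–C16.
2. The succinimide ring is formed last, by acyl transfer within an Evans syn-aldol adduct (C12–C13 bond) of a C12 aldehyde. C8=C17 comes from dehydration of a tertiary C8 carbinol, and the aldehyde from a C9 allyl group.
3. Both carbocycles arise in one operation from an acyclic 1,2-dione triene. SnCl4 activates the C7/C8 dione, C9 of the (E)-C9=C10 alkene adds to C8 (ring B), and the terminal vinyl group then closes ring A through the C1–C10 bond with chloride capture at C2.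
4. Enabling feature: in ring A the C2–Cl carbon lies 1,3 to the quaternary C10 across the C1 methylene, which is the pattern left by a tertiary cation, a vinyl group and chloride. In ring B, C7–O next to C8=C17 is the footprint of a 1,2-dione. The axial methyl groups on C4 and C10 steer chloride to the equatorial 2α position.
5. The acyclic precursor carries a single stereocentre (C5), set by chirality transfer in an Eschenmoser–Claisen rearrangement from a carbinol made by catalytic asymmetric allylboration.

Key step: step 5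

Assumption: (R)-TRIP is taken to deliver the allyl group to the Re face of enal 3 (giving the 4R alcohol); if the sense is the opposite, the enantiomeric catalyst is used.

**Route**

Step 1
Reactants: 1 2,2-dimethylpent-4-enal; 2 2-(triphenylphosphoranylidene)propanal
Product: 3 (2E)-2,4,4-trimethylhepta-2,6-dienal
Conditions: toluene, 110 °C
Reagents that add atoms: none
Why: Wittig olefination with a formyl-stabilised ylide, which should give the (E)-2-methyl enal under thermodynamic control; the α-quaternary aldehyde cannot enolise.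

Step 2
Reactants: 3 (2E)-2,4,4-trimethylhepta-2,6-dienal
Product: 4 (4R,5E)-5,7,7-trimethyldeca-1,5,9-trien-4-ol
Conditions: allylboronic acid pinacol ester (1.3 equiv), (R)-TRIP [(R)-3,3'-bis(2,4,6-triisopropylphenyl)-1,1'-binaphthyl-2,2'-diyl hydrogen phosphate] (5 mol %), toluene, −30 °C; aqueous work-up
Reagents that add atoms: allylboronic acid pinacol ester, C=CCB1OC(C)(C)C(C)(C)O1
Why: chiral phosphoric acid-catalysed allylboration through a closed six-membered chair transition state, in which Re-face delivery of the allyl group should set the carbinol carbon (future C9) as R.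

Step 3
Reactants: 4 (4R,5E)-5,7,7-trimethyldeca-1,5,9-trien-4-ol
Product: 5 (3S,4E)-N,N,4-trimethyl-3-(2-methylpent-4-en-2-yl)octa-4,7-dienamide
Conditions: CH3C(OMe)2NMe2 (4 equiv), xylenes, 140 °C
Reagents that add atoms: N,N-dimethylacetamide dimethyl acetal, COC(C)(OC)N(C)C
Why: Eschenmoser–Claisen [3,3]-sigmatropic rearrangement through a chair with the allyl substituent of the carbinol carbon equatorial, which should transfer the carbinol chirality to C5 (S) and give the (E)-C9=C10 alkene.

Step 4
Reactants: 5 (3S,4E)-N,N,4-trimethyl-3-(2-methylpent-4-en-2-yl)octa-4,7-dienamide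
Product: 7 (5S,6E)-6-methyl-5-(2-methylpent-4-en-2-yl)deca-6,9-diene-2,3-dione, via enol ether 6 (not isolated)
Conditions: ethyl vinyl ether, t-BuLi, THF, −78 to 0 °C; then 5, −78 °C; then 1 M aq. HCl, THF, 23 °C
Reagents that add atoms: ethyl vinyl ether, C=COCC (as 1-ethoxyvinyllithium); water, O
Why: acyl-anion-equivalent addition to a tertiary amide (the stable tetrahedral intermediate prevents over-addition) followed by enol ether hydrolysis to the 1,2-dione; C5 is not α to a carbonyl and keeps its configuration.

Step 5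
Reactants: 7 (5S,6E)-6-methyl-5-(2-methylpent-4-en-2-yl)deca-6,9-diene-2,3-dione
Product: 8 2α-chloro-8α-hydroxy-4,4,8β,10β-tetramethyl-9β-(prop-2-enyl)-5α-decalin-7-one
Conditions: SnCl4 (2.2 equiv), CH2Cl2, −78 to −40 °C; then sat. aq. NaHCO3
Reagents that add atoms: tin tetrachloride SnCl4, Cl[Sn](Cl)(Cl)Cl
Why: Proposed new method: bidentate SnCl4 chelation makes the C7/C8 dione a strong carbonyl electrophile; C9 of the (E)-C9=C10 alkene adds to C8 through a chair (ring B, 6-endo-trig at the alkene with the carbonyl oxygen exocyclic), the charge developing at C10 is taken up antiperiplanar by the terminal carbon of the vinyl group (ring A, 6-endo-trig, the C1–C10 bond), and the incipient secondary C2 cation collapses with chloride from the stannate, so that the C8–C9, C1–C10 and C2–Cl bonds form in one operation. The closest known reaction types are Lewis-acid carbonyl-ene/Prins cyclisations of 1,2-dicarbonyl compounds and cation–olefin polycyclisations that end on a vinyl group with halide capture (halo-Prins); their combination on a dione triene is not known. The new stereocentres should be controlled as follows: C8 by the chelate (oxygen equatorial, CH3 axial), C9 by the E alkene (allyl equatorial), C10 by anti addition across C9=C10 in a chair–chair arrangement with the bulky C5 substituent equatorial (H5 and CH3-20 trans, absolute configuration relayed from C5), and C2 by antiperiplanar equatorial entry of chloride on the face remote from the axial C4 and C10 methyl groups. The step needs initiation at the trisubstituted alkene only, which is secured because only C9 can reach C8 through a six-membered chair and leave a tertiary cation. It also needs ring A closure to outrun proton loss from C10, which is secured because the C10 cation re-forms reversibly from its chloride or alkene forms under SnCl4/HCl whereas the secondary chloride of 8 does not re-ionise.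

Step 6
Reactants: 8 2α-chloro-8α-hydroxy-4,4,8β,10β-tetramethyl-9β-(prop-2-enyl)-5α-decalin-7-one
Product: 9 2α-chloro-4,4,8β,10β-tetramethyl-9β-(prop-2-enyl)-5α-decalin-7β,8α-diol
Conditions: NaBH4, MeOH/CH2Cl2, −20 °C
Reagents that add atoms: none
Why: hydride reduction of the ketone, in which axial attack from the α face (away from the axial 8β and 10β methyl groups) should give the equatorial 7β alcohol.

Step 7
Reactants: 9 2α-chloro-4,4,8β,10β-tetramethyl-9β-(prop-2-enyl)-5α-decalin-7β,8α-diol
Product: 10 7β-acetoxy-2α-chloro-4,4,8β,10β-tetramethyl-9β-(prop-2-enyl)-5α-decalin-8α-ol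
Conditions: Ac2O, pyridine, DMAP (cat.), CH2Cl2, 0 to 23 °C
Reagents that add atoms: acetic anhydride, CC(=O)OC(C)=O
Why: acylation that should be selective for the secondary alcohol, since the tertiary C8 hydroxyl is too hindered to react.

Step 8
Reactants: 10 7β-acetoxy-2α-chloro-4,4,8β,10β-tetramethyl-9β-(prop-2-enyl)-5α-decalin-8α-ol
Product: 11 7β-acetoxy-2α-chloro-4,4,10β-trimethyl-8-methylidene-9β-(prop-2-enyl)-5α-decalin
Conditions: SOCl2, pyridine, CH2Cl2, −78 °C
Reagents that add atoms: none
Why: E2 dehydration through the chlorosulfite, in which the equatorial leaving group on C8 has antiperiplanar hydrogens only on the C17 methyl group, so the exocyclic alkene should form; the β-acetoxy group disfavours ionisation.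

Step 9
Reactants: 11 7β-acetoxy-2α-chloro-4,4,10β-trimethyl-8-methylidene-9β-(prop-2-enyl)-5α-decalin
Product: 13 (7β-acetoxy-2α-chloro-4,4,10β-trimethyl-8-methylidene-5α-decalin-9β-yl)acetaldehyde, via vicinal diol 12 (not isolated)
Conditions: OsO4 (2 mol %), N-methylmorpholine N-oxide (1.1 equiv), acetone/H2O, 0 °C; then NaIO4, THF/pH 7 buffer, 0 °C
Reagents that add atoms: N-methylmorpholine N-oxide, C[N+]1([O-])CCOCC1 (oxygen relayed by OsO4)
Why: Lemieux–Johnson-type dihydroxylation and periodate cleavage, which should take the unhindered monosubstituted alkene in preference to the exocyclic alkene flanked by C7 and C9 and deactivated by the allylic acetate.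

Step 10
Reactants: 14 3-cyanopropanoic acid; 15 (4R)-4-benzyl-1,3-oxazolidin-2-one
Product: 17 (4R)-4-benzyl-3-(3-cyanopropanoyl)-1,3-oxazolidin-2-one, via mixed anhydride 16 (not isolated)
Conditions: pivaloyl chloride, Et3N, THF, −20 °C; then 15, LiCl, 23 °C
Reagents that add atoms: none
Why: N-acylation of the oxazolidinone through the pivalic mixed anhydride, which is attacked at the less hindered carbonyl.

Step 11
Reactants: 13 (7β-acetoxy-2α-chloro-4,4,10β-trimethyl-8-methylidene-5α-decalin-9β-yl)acetaldehyde; 17 (4R)-4-benzyl-3-(3-cyanopropanoyl)-1,3-oxazolidin-2-one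
Product: 19 (4R)-4-benzyl-3-[(2R,3S)-2-(cyanomethyl)-3-hydroxy-4-(7β-acetoxy-2α-chloro-4,4,10β-trimethyl-8-methylidene-5α-decalin-9β-yl)butanoyl]-1,3-oxazolidin-2-one, via boron enolate 18 (not isolated)
Conditions: 17, Bu2BOTf, Et3N, CH2Cl2, −78 to 0 °C; then 13, −78 to 0 °C; then pH 7 buffer, MeOH, H2O2, 0 °C
Reagents that add atoms: none
Why: Evans syn-aldol reaction, in which the (Z)-boron enolate reacts through a closed chair transition state and the (R)-benzyl auxiliary should set C12 as S and C13 as R regardless of the remote C9 centre.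

Step 12
Reactants: 19 (4R)-4-benzyl-3-[(2R,3S)-2-(cyanomethyl)-3-hydroxy-4-(7β-acetoxy-2α-chloro-4,4,10β-trimethyl-8-methylidene-5α-decalin-9β-yl)butanoyl]-1,3-oxazolidin-2-one
Product: 21 haterumaimide N, via primary amide 20 (not isolated)
Conditions: PtH(PMe2OH)(PMe2O)2H (5 mol %), EtOH/H2O 4:1, 80 °C
Reagents that add atoms: water, O
Why: neutral platinum-catalysed nitrile hydration, after which the primary amide nitrogen should attack the activated exocyclic imide carbonyl (5-exo-trig acyl transfer, as in succinimide formation from asparagine residues) to close the succinimide and expel the auxiliary without touching C12 or C13.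

**Compound list**

1 | 2,2-dimethylpent-4-enal | C=CCC(C)(C)C=O | starting material
2 | 2-(triphenylphosphoranylidene)propanal | CC(C=O)=P(c1ccccc1)(c1ccccc1)c1ccccc1 | starting material
3 | (2E)-2,4,4-trimethylhepta-2,6-dienal | C=CCC(C)(C)/C=C(\C)C=O | intermediate
4 | (4R,5E)-5,7,7-trimethyldeca-1,5,9-trien-4-ol | C=CCC(C)(C)/C=C(\C)[C@H](O)CC=C | intermediate
5 | (3S,4E)-N,N,4-trimethyl-3-(2-methylpent-4-en-2-yl)octa-4,7-dienamide | CN(C)C(=O)C[C@@H](C(C)(C)CC=C)/C(C)=C/CC=C | intermediate
6 | (5S,6E)-2-ethoxy-6-methyl-5-(2-methylpent-4-en-2-yl)deca-1,6,9-trien-3-one (enol ether, not isolated) | C=C(OCC)C(=O)C[C@@H](C(C)(C)CC=C)/C(C)=C/CC=C | intermediate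
7 | (5S,6E)-6-methyl-5-(2-methylpent-4-en-2-yl)deca-6,9-diene-2,3-dione | CC(=O)C(=O)C[C@@H](C(C)(C)CC=C)/C(C)=C/CC=C | intermediate
8 | 2α-chloro-8α-hydroxy-4,4,8β,10β-tetramethyl-9β-(prop-2-enyl)-5α-decalin-7-one | C[C@@]1(O)C(=O)C[C@H]2C(C)(C)C[C@H](Cl)C[C@]2(C)[C@H]1CC=C | intermediate
9 | 2α-chloro-4,4,8β,10β-tetramethyl-9β-(prop-2-enyl)-5α-decalin-7β,8α-diol | C[C@@]1(O)[C@@H](O)C[C@H]2C(C)(C)C[C@H](Cl)C[C@]2(C)[C@H]1CC=C | intermediate
10 | 7β-acetoxy-2α-chloro-4,4,8β,10β-tetramethyl-9β-(prop-2-enyl)-5α-decalin-8α-ol | C[C@@]1(O)[C@@H](OC(C)=O)C[C@H]2C(C)(C)C[C@H](Cl)C[C@]2(C)[C@H]1CC=C | intermediate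
11 | 7β-acetoxy-2α-chloro-4,4,10β-trimethyl-8-methylidene-9β-(prop-2-enyl)-5α-decalin | C=C1[C@@H](OC(C)=O)C[C@H]2C(C)(C)C[C@H](Cl)C[C@]2(C)[C@H]1CC=C | intermediate
12 | 9β-(2,3-dihydroxypropyl) analogue of 11 (vicinal diol, both C12 epimers, not isolated) | C=C1[C@@H](OC(C)=O)C[C@H]2C(C)(C)C[C@H](Cl)C[C@]2(C)[C@H]1CC(O)CO | intermediate
13 | (7β-acetoxy-2α-chloro-4,4,10β-trimethyl-8-methylidene-5α-decalin-9β-yl)acetaldehyde | C=C1[C@@H](OC(C)=O)C[C@H]2C(C)(C)C[C@H](Cl)C[C@]2(C)[C@H]1CC=O | intermediate
14 | 3-cyanopropanoic acid | N#CCCC(=O)O | starting material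
15 | (4R)-4-benzyl-1,3-oxazolidin-2-one | O=C1N[C@H](Cc2ccccc2)CO1 | starting material
16 | 3-cyanopropanoic pivalic anhydride (mixed anhydride, not isolated) | N#CCCC(=O)OC(=O)C(C)(C)C | intermediate
17 | (4R)-4-benzyl-3-(3-cyanopropanoyl)-1,3-oxazolidin-2-one | N#CCCC(=O)N1[C@H](Cc2ccccc2)COC1=O | intermediate
18 | (Z)-dibutylboron enolate of 17 (not isolated) | CCCCB(CCCC)O/C(=C\CC#N)N1[C@H](Cc2ccccc2)COC1=O | intermediate
19 | (4R)-4-benzyl-3-[(2R,3S)-2-(cyanomethyl)-3-hydroxy-4-(7β-acetoxy-2α-chloro-4,4,10β-trimethyl-8-methylidene-5α-decalin-9β-yl)butanoyl]-1,3-oxazolidin-2-one | C=C1[C@@H](OC(C)=O)C[C@H]2C(C)(C)C[C@H](Cl)C[C@]2(C)[C@H]1C[C@H](O)[C@@H](CC#N)C(=O)N1[C@H](Cc2ccccc2)COC1=O | intermediate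
20 | primary amide from 19, 2-(2-amino-2-oxoethyl) in place of 2-(cyanomethyl) (not isolated) | C=C1[C@@H](OC(C)=O)C[C@H]2C(C)(C)C[C@H](Cl)C[C@]2(C)[C@H]1C[C@H](O)[C@@H](CC(N)=O)C(=O)N1[C@H](Cc2ccccc2)COC1=O | intermediate
21 | haterumaimide N | C=C1[C@@H](OC(C)=O)C[C@H]2C(C)(C)C[C@H](Cl)C[C@]2(C)[C@H]1C[C@H](O)[C@H]1CC(=O)NC1=O | target

**Step count**

Total step count: 12. Longest linear sequence: 11 steps (steps 1–9, 11 and 12); step 10 prepares the aldol partner.

**Steps most likely to fail**

Step 5 (Proposed new method). The cascade may stop after ring B, by proton loss from C10 or chloride capture at C10 before the vinyl group engages. The chain may also fold with the C5 substituent axial, which would erode the trans ring fusion. The fallback uses known chemistry in two separate operations, sets out from dione 7 and returns at 8. Ring B alone is closed with SnCl4 (1.1 equiv) in CH2Cl2 at −78 °C with a cold quench; this is a Prins cyclisation with chloride capture at the tertiary carbon and should give the monocyclic chlorohydrin 4-chloro-2-hydroxy-2,4-dimethyl-5-(2-methylpent-4-en-2-yl)-3-(prop-2-enyl)cyclohexan-1-one F1. The isolated chloride is then re-ionised at C10 with TiCl4 in CH2Cl2 at −60 °C. This Lewis-acid-mediated addition of a tertiary alkyl chloride across a terminal alkene closes ring A through the C1–C10 bond and should return 8, because the secondary chloride formed no longer ionises. In the preformed ring B the axial 8β-methyl group blocks the axial approach to C10, so the vinyl group should enter equatorially and give the trans fusion.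

Step 9. Chemoselectivity may be lost: osmylation of the exocyclic C8=C17 alkene may compete with that of the allyl group and lead to over-oxidation. The fallback cleaves the allyl group before the exocyclic alkene exists; it sets out from 10 and returns at 13. Ozonolysis of 10 (O3, CH2Cl2/MeOH, −78 °C) with NaBH4 work-up should give the 9β-(2-hydroxyethyl) diol F2. The primary hydroxyl is silylated (TBSCl, imidazole) to silyl ether F3, and dehydration as in step 8 (SOCl2, pyridine, −78 °C) should give the exocyclic alkene F4. Desilylation with HF·pyridine gives the primary alcohol F5, and Dess–Martin periodinane oxidation gives aldehyde 13.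

Step 12. Ring closure may not keep pace with hydration, and heating may bring C13 epimerisation, retro-aldol cleavage or acyl transfer to the C12 hydroxyl. The fallback removes the auxiliary first and closes the imide from a succinamic acid; it sets out from 19 and returns at 21. LiOH/H2O2 (THF/H2O, 0 °C) cleaves the oxazolidinone to the β-hydroxy cyano acid F6. The same platinum-catalysed hydration at 40 °C should give the succinamic acid F7, which is cyclodehydrated with 1,1'-carbonyldiimidazole in THF to 21.

**Further compounds**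

F1 | step 5 | 4-chloro-2-hydroxy-2,4-dimethyl-5-(2-methylpent-4-en-2-yl)-3-(prop-2-enyl)cyclohexan-1-one (ring B of 8 with chloride on C10) | C[C@@]1(O)C(=O)C[C@@H](C(C)(C)CC=C)[C@](C)(Cl)[C@H]1CC=C
F2 | step 9 | 7β-acetoxy-2α-chloro-9β-(2-hydroxyethyl)-4,4,8β,10β-tetramethyl-5α-decalin-8α-ol | C[C@@]1(O)[C@@H](OC(C)=O)C[C@H]2C(C)(C)C[C@H](Cl)C[C@]2(C)[C@H]1CCO
F3 | step 9 | tert-butyldimethylsilyl ether of F2 at the primary hydroxyl | C[C@@]1(O)[C@@H](OC(C)=O)C[C@H]2C(C)(C)C[C@H](Cl)C[C@]2(C)[C@H]1CCO[Si](C)(C)C(C)(C)C
F4 | step 9 | 7β-acetoxy-2α-chloro-4,4,10β-trimethyl-8-methylidene-9β-[2-(tert-butyldimethylsilyloxy)ethyl]-5α-decalin | C=C1[C@@H](OC(C)=O)C[C@H]2C(C)(C)C[C@H](Cl)C[C@]2(C)[C@H]1CCO[Si](C)(C)C(C)(C)C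
F5 | step 9 | 2-(7β-acetoxy-2α-chloro-4,4,10β-trimethyl-8-methylidene-5α-decalin-9β-yl)ethanol | C=C1[C@@H](OC(C)=O)C[C@H]2C(C)(C)C[C@H](Cl)C[C@]2(C)[C@H]1CCO
F6 | step 12 | (2R,3S)-2-(cyanomethyl)-3-hydroxy-4-(7β-acetoxy-2α-chloro-4,4,10β-trimethyl-8-methylidene-5α-decalin-9β-yl)butanoic acid | C=C1[C@@H](OC(C)=O)C[C@H]2C(C)(C)C[C@H](Cl)C[C@]2(C)[C@H]1C[C@H](O)[C@@H](CC#N)C(=O)O
F7 | step 12 | (2R,3S)-2-(2-amino-2-oxoethyl)-3-hydroxy-4-(7β-acetoxy-2α-chloro-4,4,10β-trimethyl-8-methylidene-5α-decalin-9β-yl)butanoic acid | C=C1[C@@H](OC(C)=O)C[C@H]2C(C)(C)C[C@H](Cl)C[C@]2(C)[C@H]1C[C@H](O)[C@@H](CC(N)=O)C(=O)O
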